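The strategy is to remove O1 of lactone A. O1 sits between the C2 carbonyl and aromatic C8a, a carbon with oxygen substituents ortho (C8) and para (C6). Without O1, unit A is a 4,5,6,7-tetramethoxy-3-arylindan-1-one that carries lactone B on its C2 (target C3). One Baeyer–Villiger oxidation shifts C8a from C2 to oxygen, enlarges the five-membered ketone ring to the six-membered lactone and delivers the fifth oxygen of ring A. The precursor is joined at C3–C3' from two halves whose diarylmethine centres come from asymmetric catalysis. Only at the ketone stage can C3 be enolised alone, so the labile 3,4-cis relation is set just before the oxidation.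

Key step: step 9

Numbering: target locants (C2 to C8a for unit A, primed for unit B) are used for all intermediates.
Stereochemical check: the target is (3S,4R,3'S,4'S), with ring A 3,4-cis and ring B 3',4'-trans. There are eight hydroxyl groups, so the protected form is an octamethyl ether.
Assumption: the ligand enantiomers in steps 3 and 5 are assigned by analogy with simpler cinnamates and coumarins. If the first chiroptical check shows the opposite sense, the mirror-image ligand is used and nothing else changes.
Design notes:
- Both aryl additions are run on acceptors without an alpha substituent, where the rhodium chemistry is reliable.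
- No condensation is asked of a mono-activated, hindered ketone.
- C4 and C4' are set by catalysts, C3' by its thermodynamic trans preference, and C3 by kinetic protonation.
- Methyl ethers come with the commercial materials and survive every step.

Step 1
Reactants: 1 1,2,3,4-tetramethoxybenzene
Product: 3 2,3,4,5-tetramethoxybenzaldehyde, via iminium chloride 2 (not isolated)
Conditions: POCl3, DMF, 0 to 80 °C; then ice-water
Reagents that add atoms: N,N-dimethylformamide, CN(C)C=O; water, O
Why: Vilsmeier–Haack formylation of an activated arene whose two free positions are equivalent, each ortho and para to a methoxy group, so only one aldehyde can form on hydrolysis of 2.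

Step 2
Reactants: 3 2,3,4,5-tetramethoxybenzaldehyde; 4 tert-butyl 2-(diethoxyphosphoryl)acetate
Product: 5 tert-butyl (E)-3-(2,3,4,5-tetramethoxyphenyl)prop-2-enoate
Conditions: LiCl, DBU, MeCN, rt
Reagents that add atoms: none
Why: Horner–Wadsworth–Emmons olefination under Masamune–Roush conditions, which with a stabilised phosphonate and an aromatic aldehyde should give the E-cinnamate.

Step 3
Reactants: 5 tert-butyl (E)-3-(2,3,4,5-tetramethoxyphenyl)prop-2-enoate; 6 4-methoxyphenylboronic acid
Product: 7 tert-butyl (3R)-3-(4-methoxyphenyl)-3-(2,3,4,5-tetramethoxyphenyl)propanoate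
Conditions: [RhCl(C2H4)2]2 (1.5 mol %), (1S,4S)-2,5-diphenylbicyclo[2.2.2]octa-2,5-diene (3.3 mol %), KOH (20 mol %), dioxane/H2O 10:1, 50 °C
Reagents that add atoms: none
Why: Rhodium-catalysed asymmetric 1,4-addition of an arylboronic acid to a tert-butyl cinnamate (Hayashi–Miyaura reaction), in which the C2-symmetric chiral diene leaves one alkene face open to the aryl-rhodium species and so sets C4 as R under catalyst control.

Step 4
Reactants: 7 tert-butyl (3R)-3-(4-methoxyphenyl)-3-(2,3,4,5-tetramethoxyphenyl)propanoate
Product: 10 (3R)-4,5,6,7-tetramethoxy-3-(4-methoxyphenyl)indan-1-one, via carboxylic acid 8 (not isolated), via mixed anhydride 9 (not isolated)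
Conditions: TFA, CH2Cl2, rt; then (CF3CO)2O, 0 °C to rt
Reagents that add atoms: none
Why: Acidolysis of the tert-butyl ester followed by intramolecular Friedel–Crafts acylation through the mixed trifluoroacetic anhydride, which can close the five-membered ring only onto the single free position of the tetramethoxyphenyl ring (ortho and para to methoxy groups, whereas the anisyl ortho positions are meta to their donor) and does not touch C4.

Step 5
Reactants: 11 5,7-dimethoxycoumarin; 6 4-methoxyphenylboronic acid
Product: 12 (4S)-5,7-dimethoxy-4-(4-methoxyphenyl)chroman-2-one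
Conditions: Rh(acac)(C2H4)2 (3 mol %), (S)-SEGPHOS (3.3 mol %), dioxane/H2O 10:1, 60 °C
Reagents that add atoms: none
Why: Hayashi–Miyaura 1,4-addition to a coumarin that is unsubstituted at C3', the substrate class for which this catalyst type is established, with the bisphosphine pocket selecting the alkene face and setting C4' as S.

Step 6
Reactants: 10 (3R)-4,5,6,7-tetramethoxy-3-(4-methoxyphenyl)indan-1-one; 12 (4S)-5,7-dimethoxy-4-(4-methoxyphenyl)chroman-2-one
Product: 15 (2R,3R)-4,5,6,7-tetramethoxy-3-(4-methoxyphenyl)-2-[(3S,4S)-5,7-dimethoxy-4-(4-methoxyphenyl)-2-oxochroman-3-yl]indan-1-one (indanone 2,3-trans; lactone 3,4-trans), via indanone lithium enolate 13 (not isolated), via lactone lithium enolate 14 (not isolated)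
Conditions: LDA, THF, −78 °C (10 and excess 12 added to the base); Fe(acac)3 (2.2 equiv), −78 °C to rt
Reagents that add atoms: none
Why: Oxidative enolate heterocoupling, in which trivalent iron oxidises one lithium enolate to an alpha-carbonyl radical that is captured by the other enolate and a second equivalent of oxidant completes the C3–C3' bond, each ring being attacked on the face opposite its neighbouring aryl group to give the 3,4-trans and 3',4'-trans arrangements that are also the thermodynamic ones (stray epimers can be funnelled to 15 with a trace of DBU).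

Step 7
Reactants: 15 the trans,trans keto lactone
Product: 16 (3S,4S)-5,7-dimethoxy-4-(4-methoxyphenyl)-3-[(1S)-4,5,6,7-tetramethoxy-1-(4-methoxyphenyl)-3-(trimethylsilyloxy)-1H-inden-2-yl]chroman-2-one (C4 unchanged in space; its descriptor changes only through the priority rules)
Conditions: TMSOTf (1.2 equiv), Et3N, CH2Cl2, 0 °C
Reagents that add atoms: trimethylsilyl trifluoromethanesulfonate, C[Si](C)(C)OS(=O)(=O)C(F)(F)F
Why: Soft enolisation to a silyl enol ether, chemoselective because the donor-substituted aryl ketone oxygen is far more Lewis basic than the aryl lactone carbonyl, so that only C3 is flattened while C4, C3' and C4' stay as set.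

Step 8
Reactants: 16 the silyl enol ether
Product: 17 (2S,3R)-4,5,6,7-tetramethoxy-3-(4-methoxyphenyl)-2-[(3S,4S)-5,7-dimethoxy-4-(4-methoxyphenyl)-2-oxochroman-3-yl]indan-1-one (indanone 2,3-cis; used at once)
Conditions: Bu4NF, AcOH, THF, −78 °C; cold pH 7 buffer
Reagents that add atoms: none
Why: Kinetic protonation of the enolate released by fluoride, in which the proton reaches C3 from the face opposite the pseudo-axial C4 aryl group, so that lactone B ends on the aryl face and C3 becomes S (3,4-cis), while the weak acetate base at low temperature should not re-enolise the product.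

Step 9
Reactants: 17 the cis keto lactone
Product: 19 (3S,4R)-5,6,7,8-tetramethoxy-4-(4-methoxyphenyl)-3-[(3S,4S)-5,7-dimethoxy-4-(4-methoxyphenyl)-2-oxochroman-3-yl]chroman-2-one (octamethyl ether of the target), via peroxy hemiketal 18 (not isolated)
Conditions: m-CPBA (3 equiv), Na2HPO4 (6 equiv), CH2Cl2, 0 °C to rt, dark
Reagents that add atoms: m-chloroperbenzoic acid, OOC(=O)c1cccc(Cl)c1
Why: Baeyer–Villiger oxidation: the peracid adds to the C2 ketone of 17 from the face that carries only H3 and H4 to give peroxy hemiketal 18, whose O–O bond breaks as C8a shifts from C2 to oxygen. The closest known reaction type is the peracid conversion of 3-aryl-1-indanones into 4-aryl-3,4-dihydrocoumarins. The ring is not closed by attack of one chain end on another; the five-membered ketone ring grows to the six-membered lactone A by a 1,2-shift within the ring that inserts O1 into the C2–C8a bond. No stereocentre is created, and C3, C4, C3' and C4' are retained because none of them migrates and the medium stays close to neutral. The step needs migration of aryl C8a rather than secondary C3, which the C8 (ortho) and C6 (para) methoxy groups secure by stabilising the positive charge on the migrating ring, while C3 is slowed by its bulk and by the inductive pull of the nearby C2' carbonyl. It also needs the ketone to react before the anisole-type rings and C3 to hold its configuration, and both are served by a weakly acidic peracid, the solid phosphate buffer and low temperature.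

Step 10
Reactants: 19 the octamethyl ether
Product: 20 (3S,4R,3'S,4'S)-5,6,7,8,5',7'-hexahydroxy-4,4'-bis(4-hydroxyphenyl)-[3,3'-bichroman]-2,2'-dione (target CNP0064734.2)
Conditions: BBr3 (16 equiv), CH2Cl2, −78 °C to rt, argon; then degassed ice-water
Reagents that add atoms: none
Why: Boron tribromide cleavage of aryl methyl ethers is non-basic, so C3 and C3' are not enolised, both aryl lactones are closed after the acidic aqueous work-up, any acyl shift to the flanking 5-OH or 5'-OH is degenerate because both oxygenated rings are symmetric about their bond to C4 or C4', and air is excluded because the tetrahydroxylated ring A is easily oxidised.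

Compound list
1 | 1,2,3,4-tetramethoxybenzene | COc1ccc(OC)c(OC)c1OC | starting material
2 | N,N-dimethyl(2,3,4,5-tetramethoxybenzylidene)iminium chloride | C[N+](C)=Cc1cc(OC)c(OC)c(OC)c1OC.[Cl-] | intermediate
3 | 2,3,4,5-tetramethoxybenzaldehyde | O=Cc1cc(OC)c(OC)c(OC)c1OC | intermediate
4 | tert-butyl 2-(diethoxyphosphoryl)acetate | CCOP(=O)(CC(=O)OC(C)(C)C)OCC | starting material
5 | tert-butyl (E)-3-(2,3,4,5-tetramethoxyphenyl)prop-2-enoate | CC(C)(C)OC(=O)/C=C/c1cc(OC)c(OC)c(OC)c1OC | intermediate
6 | 4-methoxyphenylboronic acid | COc1ccc(B(O)O)cc1 | starting material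
7 | tert-butyl (3R)-3-(4-methoxyphenyl)-3-(2,3,4,5-tetramethoxyphenyl)propanoate | CC(C)(C)OC(=O)C[C@H](c1ccc(OC)cc1)c1cc(OC)c(OC)c(OC)c1OC | intermediate
8 | (3R)-3-(4-methoxyphenyl)-3-(2,3,4,5-tetramethoxyphenyl)propanoic acid | OC(=O)C[C@H](c1ccc(OC)cc1)c1cc(OC)c(OC)c(OC)c1OC | intermediate
9 | mixed anhydride of 8 with trifluoroacetic acid | O=C(C[C@H](c1ccc(OC)cc1)c1cc(OC)c(OC)c(OC)c1OC)OC(=O)C(F)(F)F | intermediate
10 | (3R)-4,5,6,7-tetramethoxy-3-(4-methoxyphenyl)indan-1-one | O=C1c2c(OC)c(OC)c(OC)c(OC)c2[C@@H](c2ccc(OC)cc2)C1 | intermediate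
11 | 5,7-dimethoxycoumarin | O=c1ccc2c(OC)cc(OC)cc2o1 | starting material
12 | (4S)-5,7-dimethoxy-4-(4-methoxyphenyl)chroman-2-one | O=C1C[C@@H](c2ccc(OC)cc2)c2c(OC)cc(OC)cc2O1 | intermediate
13 | lithium enolate of 10 | [Li+].[O-]C1=C[C@H](c2ccc(OC)cc2)c2c(OC)c(OC)c(OC)c(OC)c12 | intermediate
14 | lithium enolate of 12 | [Li+].[O-]C1=C[C@@H](c2ccc(OC)cc2)c2c(OC)cc(OC)cc2O1 | intermediate
15 | trans,trans keto lactone, (3R,4R,3'S,4'S) in target numbering | O=C1c2c(OC)c(OC)c(OC)c(OC)c2[C@@H](c2ccc(OC)cc2)[C@@H]1[C@H]1C(=O)Oc2cc(OC)cc(OC)c2[C@@H]1c1ccc(OC)cc1 | intermediate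
16 | trimethylsilyl enol ether of 15 (C2=C3) | C[Si](C)(C)OC1=C([C@H]2C(=O)Oc3cc(OC)cc(OC)c3[C@@H]2c2ccc(OC)cc2)[C@H](c2ccc(OC)cc2)c2c(OC)c(OC)c(OC)c(OC)c12 | intermediate
17 | cis keto lactone, (3S,4R,3'S,4'S) in target numbering, precursor of the key step | O=C1c2c(OC)c(OC)c(OC)c(OC)c2[C@@H](c2ccc(OC)cc2)[C@H]1[C@H]1C(=O)Oc2cc(OC)cc(OC)c2[C@@H]1c1ccc(OC)cc1 | intermediate
18 | peroxy hemiketal of 17 with m-chloroperbenzoic acid (C2 configuration of no consequence) | OC1(OOC(=O)c2cccc(Cl)c2)c2c(OC)c(OC)c(OC)c(OC)c2[C@@H](c2ccc(OC)cc2)[C@H]1[C@H]1C(=O)Oc2cc(OC)cc(OC)c2[C@@H]1c1ccc(OC)cc1 | intermediate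
19 | octamethyl ether of the target, (3S,4R,3'S,4'S) | O=C1Oc2c(OC)c(OC)c(OC)c(OC)c2[C@@H](c2ccc(OC)cc2)[C@H]1[C@H]1C(=O)Oc2cc(OC)cc(OC)c2[C@@H]1c1ccc(OC)cc1 | intermediate
20 | CNP0064734.2, (3S,4R,3'S,4'S) | O=C1Oc2c(O)c(O)c(O)c(O)c2[C@@H](c2ccc(O)cc2)[C@H]1[C@H]1C(=O)Oc2cc(O)cc(O)c2[C@@H]1c1ccc(O)cc1 | target

Total step count: 10. Longest linear sequence: 9 (steps 1, 2, 3, 4, 6, 7, 8, 9, 10).

Steps most likely to fail

1. Step 9 (key step).
- What may go wrong: the peracid may add only slowly to a carbonyl that is crowded by the C8 methoxy group and the C3 substituent and deactivated by the ring donors. These donors are mutually buttressed and twisted, so they also assist the migration less than in a simple dimethoxyphenyl ketone. Epimerisation at C3, migration of C3 or oxidation of the anisole-type rings could then gain ground.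
- Fallback, from 17 back to 19: the ketone is reduced with BH3·SMe2 and a catalytic oxazaborolidine (Corey–Bakshi–Shibata conditions, −20 °C; borane leaves aryl lactones alone) to the indan-1-ol F1, in which C3 can no longer enolise. Urea–hydrogen peroxide with catalytic TsOH exchanges the donor-stabilised benzylic hydroxyl group for a hydroperoxy group to give the benzylic hydroperoxide F2. The same acid triggers its Hock rearrangement: C8a migrates to oxygen and the oxocarbenium ion takes up water to give the chroman-2-ol F3. Dess–Martin periodinane buffered with NaHCO3 oxidises this lactol to 19.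

2. Step 6.
- What may go wrong: homocoupling of either enolate, further oxidation of the alpha-carbonyl radicals by loss of the doubly benzylic hydrogen (dehydrogenation to the unsaturated ketone or lactone), or low conversion caused by crowding at both carbons.
- Fallback, from 10 and 12 back to 15: TMSOTf and Et3N convert 10 into the silyl enol ether F4, and LiHMDS followed by NBS converts 12 into the trans-3-bromolactone F5. Blue-light irradiation of both with fac-Ir(ppy)3 and 2,6-lutidine in MeCN cleaves the C–Br bond by electron transfer. The electrophilic C3' radical adds to the electron-rich C3 of F4, and oxidation and desilylation of the alpha-siloxybenzyl radical give 15 (after DBU equilibration). Polarity matching excludes homocoupling, and both catalyst-set centres are kept.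

3. Step 8.
- What may go wrong: poor facial selectivity of the proton transfer, or re-enolisation and drift to the trans isomer during warming and work-up.
- Fallback, from 16 back to 17: NBS at −78 °C gives the alpha-bromoketone F6, with bromine entering anti to the C4 aryl group. Bu3SnH with Et3B/air in toluene at −78 °C then generates the planar C3 radical, which takes a hydrogen atom on its open face under neutral conditions. The cis centre is thus formed without any acid or base present.

Further compounds
F1 | step 9 | (2S,3R)-4,5,6,7-tetramethoxy-3-(4-methoxyphenyl)-2-[(3S,4S)-5,7-dimethoxy-4-(4-methoxyphenyl)-2-oxochroman-3-yl]indan-1-ol (carbinol centre of no consequence) | OC1c2c(OC)c(OC)c(OC)c(OC)c2[C@@H](c2ccc(OC)cc2)[C@H]1[C@H]1C(=O)Oc2cc(OC)cc(OC)c2[C@@H]1c1ccc(OC)cc1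
F2 | step 9 | 1-hydroperoxide corresponding to F1 | OOC1c2c(OC)c(OC)c(OC)c(OC)c2[C@@H](c2ccc(OC)cc2)[C@H]1[C@H]1C(=O)Oc2cc(OC)cc(OC)c2[C@@H]1c1ccc(OC)cc1
F3 | step 9 | chroman-2-ol (lactol) corresponding to lactone A of 19 | OC1Oc2c(OC)c(OC)c(OC)c(OC)c2[C@@H](c2ccc(OC)cc2)[C@H]1[C@H]1C(=O)Oc2cc(OC)cc(OC)c2[C@@H]1c1ccc(OC)cc1
F4 | step 6 | (1R)-4,5,6,7-tetramethoxy-1-(4-methoxyphenyl)-3-(trimethylsilyloxy)-1H-indene | C[Si](C)(C)OC1=C[C@H](c2ccc(OC)cc2)c2c(OC)c(OC)c(OC)c(OC)c12
F5 | step 6 | (3R,4S)-3-bromo-5,7-dimethoxy-4-(4-methoxyphenyl)chroman-2-one (trans) | Br[C@H]1C(=O)Oc2cc(OC)cc(OC)c2[C@@H]1c1ccc(OC)cc1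
F6 | step 8 | 2-bromo derivative of 17 (bromine anti to the C4 aryl group) | O=C1c2c(OC)c(OC)c(OC)c(OC)c2[C@@H](c2ccc(OC)cc2)[C@@]1(Br)[C@H]1C(=O)Oc2cc(OC)cc(OC)c2[C@@H]1c1ccc(OC)cc1
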